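**Retrosynthetic overview**

1. Numbering: ring C1 (CH with the chain), C2 (=CH2), C3 (allylic CHBr), C4 (CH2), C5 (CHBr), C6 (CMe2); chain C1'H2–C2'H2–C3'(Me)(OH)–C4'H=C5'H2; "top" is the face of ring C1–C6 that carries C1'. The strategy rests on C1' at C1 and the heteroatom at C5 being 1,3-related across C6, so that C1–C1'–C5–C6 maps onto the cyclobutanone ring of chrysanthenone with C1' as the ketone carbon.
2. C5–O and C1'(=O) come from Baeyer–Villiger insertion of oxygen into the C5–C1' bond of 2,3-epoxychrysanthenone, which gives a bridged γ-lactone; the oxirane masks C2=CH2 and C3–O and lowers the migratory aptitude of C1.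
3. The epoxy ketone comes from chrysanthenone (face-selective epoxidation), and chrysanthenone from (−)-verbenone by a photochemical 1,3-shift.
4. Chain: lactone → lactol → C1'=C2' vinyl → C2' boronate → lithiation–borylation with (R)-but-3-en-2-yl carbamate (sets C3'). Halogens: C5–Br by SN2 inversion early; C3 by oxirane → allylic alcohol → Mitsunobu inversion → SN2 bromination last.
5. Ring order: carbocycle C1–C6 and the four-membered ketone ring (step 1), oxirane (step 2), five-membered lactone by ring expansion (step 3); the lactone (steps 4–5) and the oxirane (step 10) are opened again.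

Key step: step 3

Remark: an oxirane fused to the six-membered ring can only be cis-fused, so in the epoxy ketone and the epoxy lactone both oxirane carbons carry oxygen on the face of the carbonyl (later lactone) bridge; the SMILES strings below are written accordingly.

**Route**

Step 1
Reactants: 1 (1S,5S)-(−)-verbenone
Product: 2 (1R,5S)-chrysanthenone
Conditions: hν (Pyrex, λ > 300 nm), cyclohexane, rt, stopped at partial conversion
Reagents that add atoms: none
Why: Photochemical 1,3-alkyl shift of the enone (the CMe2 bridge moves from the γ- to the α-carbon); the bridgehead next to the carbonyl is untouched and the second bridgehead is dictated by the bridged ring, and irradiation is kept short because Norrish type 1 cleavage of the product to an achiral ketene would erode optical purity.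

Step 2
Reactants: 2 (1R,5S)-chrysanthenone
Product: 3 2,3-epoxychrysanthenone (oxirane oxygen on the face of the C=O bridge)
Conditions: dimethyldioxirane (acetone solution), CH2Cl2, 0 °C
Reagents that add atoms: dimethyldioxirane, CC1(C)OO1
Why: Dioxirane epoxidation of the trisubstituted alkene from the face of the small carbonyl bridge, anti to the CMe2 bridge whose syn methyl covers the other face (as in α-pinene), sets C2 and C3; the neutral oxidant does not oxidise the cyclobutanone.

Step 3
Reactants: 3 2,3-epoxychrysanthenone
Product: 5 epoxy bridged lactone (C1–C1'(=O)–O–C5), via Criegee adduct 4 (not isolated)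
Conditions: mCPBA, NaHCO3, CH2Cl2, 0 °C → rt
Reagents that add atoms: mCPBA, OOC(=O)c1cccc(Cl)c1
Why: Baeyer–Villiger oxidation: the peracid adds to the strained carbonyl from the exo face (the endo face is screened by the oxirane oxygen) to give the tetrahedral peroxyester adduct 4, and 1,2-shift of the C5–C1' bond to oxygen with loss of 3-chlorobenzoate opens the four-membered ring. The closest known reaction type is the peracid ring expansion of fused and bridged cyclobutanones to γ-lactones. The five-membered lactone ring (C1, C1', O, C5, C6) is not closed by cyclisation but arises by ring expansion through this 1,2-shift, which leaves carbocycle C1–C6 as the six-membered ring of a 6-oxabicyclo[3.2.1]octan-7-one. The new C5–O stereocentre is fixed by the retention of configuration that is general for the migrating carbon, so that O on C5 is cis to C1' on C1. The step needs migration of C5 in preference to C1: both are bridgehead methines, but C1 is attached to the oxygen-bearing quaternary oxirane carbon C2, whose σ-acceptor effect disfavours the partial positive charge of the migrating carbon, whereas C5 is flanked only by CH2 and CMe2; the bicarbonate buffer keeps the oxirane closed.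

Step 4
Reactants: 5 epoxy bridged lactone
Product: 6 epoxy lactol (C1' hemiacetal; anomer mixture)
Conditions: iBu2AlH (1.1 equiv), CH2Cl2, −78 °C; aq. potassium sodium tartrate
Reagents that add atoms: none
Why: Partial reduction of a lactone by a dialkylaluminium hydride stops at the stable tetrahedral aluminate at low temperature, and the trisubstituted oxirane is not attacked under these conditions.

Step 5
Reactants: 6 epoxy lactol
Product: 8 vinyl epoxy alcohol (C1 vinyl and C5–OH both top), via hydroxy aldehyde 7 (not isolated)
Conditions: Ph3PCH3Br, KOtBu (excess ylide), THF, 0 °C → rt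
Reagents that add atoms: methyltriphenylphosphonium bromide, C[P+](c1ccccc1)(c1ccccc1)c1ccccc1.[Br-]
Why: Wittig methylenation of the ring-opened aldehyde tautomer 7 with an unstabilised ylide; addition to the carbonyl at 0 °C should outrun enolisation toward the oxirane, and no stereocentre is touched.

Step 6
Reactants: 8 vinyl epoxy alcohol
Product: 9 vinyl epoxy bromide (C5–Br bottom)
Conditions: CBr4, PPh3, 2,6-lutidine, CH2Cl2, 0 → 40 °C
Reagents that add atoms: carbon tetrabromide, BrC(Br)(Br)Br
Why: Appel bromination: SN2 displacement of the phosphonium-activated oxygen by bromide inverts C5 and puts Br trans to the C1 substituent; the bromide enters from the bottom face, which carries only hydrogens at C1 and C3 at this stage, and the lutidine scavenges acid to protect the oxirane.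

Step 7
Reactants: 9 vinyl epoxy bromide
Product: 10 C2' pinacol boronate
Conditions: pinacolborane, [Ir(cod)Cl]2 (cat.), dppm (cat.), CH2Cl2, rt
Reagents that add atoms: pinacolborane, CC1(C)OBOC1(C)C
Why: Iridium-catalysed anti-Markovnikov hydroboration of a monosubstituted alkene places boron on the terminal carbon C2'; the oxirane and the hindered secondary bromide are inert.

Step 8
Reactants: 11 (R)-but-3-en-2-ol
Product: 12 (R)-but-3-en-2-yl N,N-diisopropylcarbamate
Conditions: NaH, THF, 0 °C; iPr2NCOCl, reflux
Reagents that add atoms: N,N-diisopropylcarbamoyl chloride, CC(C)N(C(C)C)C(Cl)=O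
Why: O-carbamoylation of the sodium alkoxide; the stereocentre is not involved.

Step 9
Reactants: 10 C2' pinacol boronate; 12 (R)-but-3-en-2-yl N,N-diisopropylcarbamate
Product: 16 epoxy tertiary alcohol (3'S), via lithiated carbamate 13 (not isolated), via lithium boronate complex 14 (not isolated), via tertiary boronic ester 15 (not isolated)
Conditions: 12 (1.5 equiv), sBuLi (1.4 equiv), TMEDA, Et2O, −78 °C; add 10, −78 °C → rt; then NaOH, H2O2, THF/H2O, 0 °C → rt
Reagents that add atoms: hydrogen peroxide, OO
Why: Lithiation–borylation–oxidation: carbamate-directed α-lithiation with retention gives 13, which is configurationally stable at −78 °C and captures the boronic ester at the α-carbon with retention (14); 1,2-migration of the primary alkyl group anti to the departing carbamate (inversion at carbon) gives 15, and oxidation of the C–B bond with retention sets C3' as S.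

Step 10
Reactants: 16 epoxy tertiary alcohol
Product: 17 allylic diol (C2=CH2; C3–OH top)
Conditions: Et2Al(TMP) (excess; from TMP, nBuLi, Et2AlCl), toluene, 0 °C
Reagents that add atoms: none
Why: Isomerisation of an oxirane to an allylic alcohol by an aluminium amide: aluminium binds the oxirane oxygen and the hindered amide removes a proton from the C2 methyl group in a syn cyclic transition state, so the exocyclic methylene forms and the C3–O bond keeps its configuration (as in α-pinene oxide → trans-pinocarveol); one equivalent of reagent is taken up by the tertiary hydroxyl.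

Step 11
Reactants: 17 allylic diol
Product: 18 C3 4-nitrobenzoate (ester oxygen bottom)
Conditions: 4-O2NC6H4CO2H, PPh3, DIAD, THF, 0 °C → rt
Reagents that add atoms: 4-nitrobenzoic acid, OC(=O)c1ccc(cc1)[N+](=O)[O-]
Why: Mitsunobu esterification: SN2 attack of the carboxylate on the activated secondary allylic alcohol inverts C3, while the tertiary C3' hydroxyl cannot be substituted; the axial C5–Br on the bottom face may slow the attack, so a prolonged reaction time is planned.

Step 12
Reactants: 18 C3 4-nitrobenzoate
Product: 19 C3-inverted diol (C3–OH bottom)
Conditions: K2CO3 (cat.), MeOH, rt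
Reagents that add atoms: none
Why: Base-catalysed methanolysis of the electron-poor aryl ester; the hindered secondary bromide and the tertiary alcohol are stable to these conditions and C3 is not epimerised.

Step 13
Reactants: 19 C3-inverted diol
Product: 20 target, (3S)-5-[(1S,3R,5R)-3,5-dibromo-2,2-dimethyl-6-methylidenecyclohexyl]-3-methylpent-1-en-3-ol
Conditions: CBr4, PPh3, CH2Cl2, −20 → 0 °C, short reaction time
Reagents that add atoms: carbon tetrabromide, BrC(Br)(Br)Br
Why: Appel bromination: SN2 displacement at the allylic carbon inverts C3 and places Br on the top face, cis to the side chain and equatorial; the tertiary alcohol is not activated at low temperature, and the short reaction time limits bromide-induced allylic transposition.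

**Compound list**

1 | (1S,5S)-(−)-verbenone, (1S,5S)-4,6,6-trimethylbicyclo[3.1.1]hept-3-en-2-one | O=C1C=C(C)[C@@H]2C[C@H]1C2(C)C | starting material
2 | (1R,5S)-chrysanthenone, (1R,5S)-2,7,7-trimethylbicyclo[3.1.1]hept-2-en-6-one | O=C1[C@H]2CC=C(C)[C@@H]1C2(C)C | intermediate
3 | 2,3-epoxychrysanthenone; cis-fused oxirane with oxygen on the face of the C=O bridge, anti to the CMe2 bridge | O=C1[C@H]2C[C@H]3O[C@@]3(C)[C@@H]1C2(C)C | intermediate
4 | Criegee adduct of 3; C1' carries OH and the 3-chlorobenzoylperoxy group (C1' configuration undefined) | OC1(OOC(=O)c2cccc(Cl)c2)[C@H]2C[C@H]3O[C@@]3(C)[C@@H]1C2(C)C | intermediate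
5 | epoxy bridged lactone; 6-oxabicyclo[3.2.1]octan-7-one with lactone bridge C1–C1'(=O)–O–C5 on the top face, oxirane C2–C3 with oxygen on the top face, C2 methyl bottom, C6 gem-dimethyl | O=C1O[C@H]2C[C@H]3O[C@@]3(C)[C@@H]1C2(C)C | intermediate
6 | epoxy lactol; C1' hemiacetal of 5, mixture of anomers | OC1O[C@H]2C[C@H]3O[C@@]3(C)[C@@H]1C2(C)C | intermediate
7 | hydroxy aldehyde; C1–CHO top, C5–OH top, oxirane oxygen top | O=C[C@@H]1[C@]2(C)O[C@@H]2C[C@H](O)C1(C)C | intermediate
8 | vinyl epoxy alcohol; C1 vinyl top, C5–OH top, C2–C3 oxirane oxygen top | C=C[C@@H]1[C@]2(C)O[C@@H]2C[C@H](O)C1(C)C | intermediate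
9 | vinyl epoxy bromide; as 8 but C5–Br on the bottom face | C=C[C@@H]1[C@]2(C)O[C@@H]2C[C@@H](Br)C1(C)C | intermediate
10 | C2' pinacol boronate; C1–CH2CH2–Bpin, oxirane and C5–Br as in 9 | CC1(C)OB(CC[C@@H]2[C@]3(C)O[C@@H]3C[C@@H](Br)C2(C)C)OC1(C)C | intermediate
11 | (R)-but-3-en-2-ol | C=C[C@@H](C)O | starting material
12 | (R)-but-3-en-2-yl N,N-diisopropylcarbamate | C=C[C@@H](C)OC(=O)N(C(C)C)C(C)C | intermediate
13 | α-lithiated carbamate; Li in place of the carbinol H with retention | C=C[C@@]([Li])(C)OC(=O)N(C(C)C)C(C)C | intermediate
14 | lithium boronate complex; boron bound to the carbamate carbon in place of Li | [Li+].C=C[C@@]([B-]1(CC[C@@H]2[C@]3(C)O[C@@H]3C[C@@H](Br)C2(C)C)OC(C)(C)C(C)(C)O1)(C)OC(=O)N(C(C)C)C(C)C | intermediate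
15 | tertiary allylic pinacol boronic ester; C3' bears Bpin, methyl, vinyl and C2' | C=C[C@](B1OC(C)(C)C(C)(C)O1)(C)CC[C@@H]1[C@]2(C)O[C@@H]2C[C@@H](Br)C1(C)C | intermediate
16 | epoxy tertiary alcohol; (3'S)-carbinol, oxirane intact, C5–Br bottom | C=C[C@@](C)(O)CC[C@@H]1[C@]2(C)O[C@@H]2C[C@@H](Br)C1(C)C | intermediate
17 | allylic diol; C2 exocyclic methylene, C3–OH top, C5–Br bottom, (3'S)-carbinol | C=C[C@@](C)(O)CC[C@@H]1C(=C)[C@H](O)C[C@@H](Br)C1(C)C | intermediate
18 | C3 4-nitrobenzoate; ester oxygen on the bottom face | C=C[C@@](C)(O)CC[C@@H]1C(=C)[C@@H](OC(=O)c2ccc(cc2)[N+](=O)[O-])C[C@@H](Br)C1(C)C | intermediate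
19 | C3-inverted diol; C3–OH bottom, C5–Br bottom | C=C[C@@](C)(O)CC[C@@H]1C(=C)[C@@H](O)C[C@@H](Br)C1(C)C | intermediate
20 | (3S)-5-[(1S,3R,5R)-3,5-dibromo-2,2-dimethyl-6-methylidenecyclohexyl]-3-methylpent-1-en-3-ol; C3–Br top, C5–Br bottom | C=C[C@@](C)(O)CC[C@@H]1C(=C)[C@H](Br)C[C@@H](Br)C1(C)C | target

**Step count**

Total: 13 steps. Longest linear sequence: 12 steps (steps 1–7 and 9–13, from verbenone).

**Steps most likely to fail**

Step 3 (key step). What may go wrong: migration of C1 instead of C5 in the Criegee adduct, that is oxygen insertion on the wrong side of the carbonyl, because the inductive bias of the oxirane is the only element that separates two bridgehead methines. Fallback: set out again from 3 and replace substrate control by catalyst control, using a Baeyer–Villiger monooxygenase (a flavin-dependent enzyme of the cyclohexanone monooxygenase type, whole cells or isolated enzyme with NADPH recycling, aqueous buffer, air). In these enzymes the migrating bond is the one held anti-periplanar to the peroxyflavin O–O bond by the active site, and panels of such enzymes are known to give either regioisomeric lactone from fused cyclobutanones under neutral conditions that spare an oxirane. The fallback comes back to the route at 5 and makes no new compound (F0).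

Step 6. What may go wrong: slow SN2 displacement at the neopentyl-type C5, with competing elimination, Wagner–Meerwein shift of a C6 methyl, or opening of the oxirane by the phosphonium bromide on warming. Fallback: set out from 8 and separate activation from displacement. The alcohol would be converted at low temperature into the C5 trifluoromethanesulfonate F1 (Tf2O, pyridine, CH2Cl2, −30 °C), a far better leaving group that needs no phosphorus reagent, and F1 would be displaced with inversion by LiBr in acetone at 0 °C → rt. The fallback comes back to the route at 9.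

Step 9. What may go wrong: capture of the boronic ester at the unsubstituted γ-terminus of the lithiated allyl carbamate instead of the α-carbon, or partial racemisation of the lithiated species, either of which would lower the yield or the purity at C3'. Fallback: set out from 9 and build C3' by coupling and reagent-controlled epoxidation. Hydroboration of 9 with 9-BBN (THF, rt) would give the B-alkyl-9-BBN adduct F2. Suzuki–Miyaura coupling of F2 with (E)-3-iodobut-2-en-1-ol (Pd(dppf)Cl2, AsPh3, Cs2CO3, DMF/THF/H2O, rt) would give the (E)-trisubstituted allylic alcohol F3. Sharpless asymmetric epoxidation (Ti(OiPr)4, L-(+)-diethyl tartrate, tBuOOH, 4 Å molecular sieves, CH2Cl2, −20 °C) would give the (3'S,4'S)-epoxy alcohol F4. Conversion into the epoxy iodide F5 (I2, PPh3, imidazole, CH2Cl2, 0 °C) and reductive ring opening with Zn in EtOH would unveil the (3'S) tertiary vinyl carbinol with retention at C3'. The fallback comes back to the route at 16.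

**Further compounds**

F0 | step 3 | none | none
F1 | step 6 | C5 trifluoromethanesulfonate of 8 (triflate on the top face) | C=C[C@@H]1[C@]2(C)O[C@@H]2C[C@H](OS(=O)(=O)C(F)(F)F)C1(C)C
F2 | step 9 | B-alkyl-9-BBN adduct of 9 (boron on C2') | C1CCC2CCCC1B2CC[C@@H]1[C@]2(C)O[C@@H]2C[C@@H](Br)C1(C)C
F3 | step 9 | (E)-allylic alcohol, C3'(Me)=C4'H–C5'H2OH | OC/C=C(\C)CC[C@@H]1[C@]2(C)O[C@@H]2C[C@@H](Br)C1(C)C
F4 | step 9 | (3'S,4'S)-3',4'-epoxy alcohol | OC[C@@H]1O[C@@]1(C)CC[C@@H]1[C@]2(C)O[C@@H]2C[C@@H](Br)C1(C)C
F5 | step 9 | (3'S,4'R)-3',4'-epoxy iodide | IC[C@@H]1O[C@@]1(C)CC[C@@H]1[C@]2(C)O[C@@H]2C[C@@H](Br)C1(C)C
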